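**Plan**

1. Labels used throughout: ring C1 (carbinol carbon carrying the C2–C4/C15 acyl chain), C5 (isobutyrate carbon), C6 (lactone O–CH), C7 (ring fusion, carries C11(Me)–C12(=O)), C8, C9, C10 (CHMe).
2. Retrosynthesis: the C3=C4 alkene goes back to a butyl carbinol (oxidation and dehydrogenation last). The lactone is cut at C7=C11 (Horner–Wadsworth–Emmons, then hydrogenation) and at O–C12, giving an α-hydroxy ketone. The C5–O, C6–O and C7–O bonds go back to the carbonyl and alkene of a cyclohept-2-enone, and C1–C2 is an aldol bond.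
3. Enabling feature: C5–C6–C7, which lie next to the fully substituted C1, map onto the C(=O)–CH=CH unit of a 7-alkoxycyclohept-2-enone. That enone is the product of a one-carbon ring expansion of a 2-alkoxycyclohexanone through its siloxycyclopropane, and the inserted CH2 becomes C6.
4. Forward order: cyclohexane first (C10 methyl, C1 oxygen), then ring expansion to the cycloheptenone, C1 quaternisation by aldol, C5, C6/C7 oxygenation, the γ-lactone ring last (C7=C11 closure, then hydrogenation), and the enone at the very end.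
5. Stereochemistry: C10 by copper-catalysed asymmetric conjugate addition; C1 by aldol anti to the C10 methyl; C5 by chelation-controlled reduction from C1; C6 by dihydroxylation anti to the C5 ester; C7 and C11 together by hydrogenation from the face of H6.

Key step: step 6

**Remarks on the chemistry**

- The ligand enantiomer in step 1 is assumed to be the one that gives the (S) centre (by analogy with the ethyl case); the other enantiomer is used if not.
- C1 in compounds 4–11 is drawn as the trans isomer expected from step 2; its epimer serves equally, because C1 is planarised in step 7.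
- The carbinol carbon C2 in compounds 14–24 is formed without control and is drawn without a stereo label; it becomes the ketone in step 14.

**Route**

Step 1
Reactants: 1 cyclohex-2-en-1-one
Product: 3 (S)-trimethyl[(3-methylcyclohex-1-en-1-yl)oxy]silane, via methylzinc enolate 2 (not isolated)
Conditions: Me2Zn, Cu(OTf)2 (cat.), (S,R,R)-phosphoramidite ligand (cat.), toluene, −30 °C; then TMSOTf, −30 → 0 °C
Reagents that add atoms: dimethylzinc (C[Zn]C); trimethylsilyl triflate (C[Si](C)(C)OS(=O)(=O)C(F)(F)F)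
Why: Copper-catalysed asymmetric conjugate addition sets C10 by catalyst control, and silylation of the zinc enolate fixes the enol ether between the carbonyl carbon and the carbon next to C10.

Step 2
Reactants: 3 (S)-trimethyl[(3-methylcyclohex-1-en-1-yl)oxy]silane
Product: 5 (2R,3S)-2-hydroxy-3-methylcyclohexan-1-one, via α-silyloxy ketone 4 (not isolated)
Conditions: mCPBA, NaHCO3, CH2Cl2, 0 °C; then 1 M HCl, THF
Reagents that add atoms: mCPBA (O=C(OO)c1cccc(Cl)c1)
Why: Rubottom oxidation, in which epoxidation anti to the neighbouring methyl group and a 1,4-silyl shift put oxygen on C1 (trans isomer expected, configuration erased later).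

Step 3
Reactants: 5 (2R,3S)-2-hydroxy-3-methylcyclohexan-1-one
Product: 6 (2R,3S)-2-(benzyloxy)-3-methylcyclohexan-1-one
Conditions: BnBr, Ag2O, CH2Cl2, rt
Reagents that add atoms: benzyl bromide (BrCc1ccccc1)
Why: Silver(I) oxide-mediated Williamson benzylation avoids strong base on the enolisable α-hydroxy ketone and installs the ether that serves as the chelating group in step 8.

Step 4
Reactants: 6 (2R,3S)-2-(benzyloxy)-3-methylcyclohexan-1-one
Product: 8 [(5S,6R)-6-(benzyloxy)-5-methylcyclohex-1-en-1-yl]oxy(trimethyl)silane, via lithium enolate 7 (not isolated)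
Conditions: LDA, THF, −78 °C; then TMSCl, Et3N
Reagents that add atoms: chlorotrimethylsilane (C[Si](C)(C)Cl)
Why: Kinetic deprotonation takes the unhindered α-methylene proton and not the alkoxy-bearing methine, so O-silylation gives the less substituted enol silane.

Step 5
Reactants: 8 [(5S,6R)-6-(benzyloxy)-5-methylcyclohex-1-en-1-yl]oxy(trimethyl)silane
Product: 9 (2R,3S)-2-(benzyloxy)-3-methyl-1-(trimethylsilyloxy)bicyclo[4.1.0]heptane
Conditions: Et2Zn, CH2I2, CH2Cl2, 0 °C → rt
Reagents that add atoms: diiodomethane (ICI)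
Why: Simmons–Smith cyclopropanation (Furukawa variant) of the electron-rich enol silane; the two new ring-fusion centres are not controlled and are lost in step 6.

Step 6
Reactants: 9 (2R,3S)-2-(benzyloxy)-3-methyl-1-(trimethylsilyloxy)bicyclo[4.1.0]heptane
Product: 11 (6S,7R)-7-(benzyloxy)-6-methylcyclohept-2-en-1-one, via β-chloro ketone 10 (not isolated)
Conditions: FeCl3, DMF, 0 °C → rt; then NaOAc, MeOH, reflux
Reagents that add atoms: none
Why: Iron(III) chloride turns the siloxycyclopropane into an iron(III) cyclopropanolate that is oxidised to the alkoxy radical; β-scission of the internal C5–C7 cyclopropane bond gives the ring-expanded secondary β-keto radical at C7, which takes up chlorine, and sodium acetate then eliminates HCl to the cyclohept-2-enone. The closest known reaction type is the Ito–Saegusa FeCl3 ring expansion of 1-siloxybicyclo[n.1.0]alkanes to 2-cycloalkenones. No ring is closed: the seven-membered ring arises from the six-membered one by opening the bond it shares with the three-membered ring, and the inserted CH2 becomes C6. No stereocentre is formed; C10 is β to the carbonyl and untouched, and the configuration at C1 is erased in step 7. The step needs cleavage of the internal rather than an external cyclopropane bond, secured by the greater stability of the secondary ring radical, and the right position for the inserted carbon, fixed by the kinetic enolisation of step 4. It places the C6=C7 alkene where the lactone O and C will be attached and leaves C1–H as the only α-hydrogen of the ketone.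

Step 7
Reactants: 11 (6S,7R)-7-(benzyloxy)-6-methylcyclohept-2-en-1-one; 12 butanal
Product: 15 (6S,7R)-7-(benzyloxy)-6-methyl-7-[1-(triethylsilyloxy)butyl]cyclohept-2-en-1-one, via lithium dienolate 13 (not isolated), via lithium aldolate 14 (not isolated)
Conditions: LDA, THF, −78 °C; butanal, −78 °C; then TESOTf, 2,6-lutidine, −78 → −40 °C
Reagents that add atoms: triethylsilyl triflate (CC[Si](CC)(CC)OS(=O)(=O)C(F)(F)F)
Why: Kinetic α′-deprotonation of the enone (the other α-carbon is now sp2) gives the alkoxy-substituted dienolate, and its aldol addition on the face anti to the pseudo-axial C10 methyl makes C1 fully substituted with O cis and C2 trans to that methyl; the aldolate is silylated in situ.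

Step 8
Reactants: 15 (6S,7R)-7-(benzyloxy)-6-methyl-7-[1-(triethylsilyloxy)butyl]cyclohept-2-en-1-one
Product: 16 (1S,6S,7S)-7-(benzyloxy)-6-methyl-7-[1-(triethylsilyloxy)butyl]cyclohept-2-en-1-ol
Conditions: Zn(BH4)2, Et2O, −20 °C
Reagents that add atoms: none
Why: Chelation-controlled 1,2-reduction in which zinc bridges the carbonyl and benzyloxy oxygens, the side chain becomes pseudo-axial, and hydride adds anti to it, giving the C5 alcohol trans to the C1 oxygen.

Step 9
Reactants: 16 (1S,6S,7S)-7-(benzyloxy)-6-methyl-7-[1-(triethylsilyloxy)butyl]cyclohept-2-en-1-ol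
Product: 17 (1S,6S,7S)-7-(benzyloxy)-6-methyl-7-[1-(triethylsilyloxy)butyl]cyclohept-2-en-1-yl 2-methylpropanoate
Conditions: isobutyryl chloride, pyridine, DMAP (cat.), CH2Cl2, 0 °C → rt
Reagents that add atoms: isobutyryl chloride (CC(C)C(=O)Cl)
Why: DMAP-catalysed acylation of the only free hydroxyl installs the isobutyrate of the target, which also steers step 10.

Step 10
Reactants: 17 (1S,6S,7S)-7-(benzyloxy)-6-methyl-7-[1-(triethylsilyloxy)butyl]cyclohept-2-en-1-yl 2-methylpropanoate
Product: 18 (1S,2R,3R,6S,7S)-7-(benzyloxy)-2,3-dihydroxy-6-methyl-7-[1-(triethylsilyloxy)butyl]cycloheptyl 2-methylpropanoate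
Conditions: OsO4 (cat.), NMO, acetone/H2O, rt
Reagents that add atoms: N-methylmorpholine N-oxide (C[N+]1([O-])CCOCC1); water (O)
Why: Upjohn dihydroxylation, with osmium adding to the cis alkene anti to the allylic acyloxy group (the usual empirical rule for allylic esters and ethers), so the C6 hydroxyl is trans to the C5 ester.

Step 11
Reactants: 18 (1S,2R,3R,6S,7S)-7-(benzyloxy)-2,3-dihydroxy-6-methyl-7-[1-(triethylsilyloxy)butyl]cycloheptyl 2-methylpropanoate
Product: 19 (1S,2S,6S,7S)-7-(benzyloxy)-2-hydroxy-6-methyl-3-oxo-7-[1-(triethylsilyloxy)butyl]cycloheptyl 2-methylpropanoate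
Conditions: TEMPO (cat.), KBr (cat.), NaOCl, aq. NaHCO3, CH2Cl2, 0 °C
Reagents that add atoms: none
Why: Anelli (TEMPO/hypochlorite) oxidation should take the C7 carbinol, which is flanked by a methylene, in preference to the C6 carbinol, which is flanked by two oxygenated carbons and is the more hindered and electron-poor.

Step 12
Reactants: 19 (1S,2S,6S,7S)-7-(benzyloxy)-2-hydroxy-6-methyl-3-oxo-7-[1-(triethylsilyloxy)butyl]cycloheptyl 2-methylpropanoate; 20 2-(diethoxyphosphoryl)propanoic acid
Product: 22 (6S,7S,8S,8aR)-7-(benzyloxy)-3,6-dimethyl-2-oxo-7-[1-(triethylsilyloxy)butyl]-4,5,6,7,8,8a-hexahydro-2H-cyclohepta[b]furan-8-yl 2-methylpropanoate, via phosphonate ester 21 (not isolated)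
Conditions: DCC, DMAP (cat.), CH2Cl2, 0 °C; then LiCl, iPr2NEt, MeCN, rt
Reagents that add atoms: none
Why: Steglich esterification of the C6 hydroxyl followed by intramolecular Horner–Wadsworth–Emmons olefination (Masamune–Roush conditions) closes the α-methyl butenolide by C7=C11 bond formation, with a base mild enough to limit β-elimination of the C5 ester.

Step 13
Reactants: 22 (6S,7S,8S,8aR)-7-(benzyloxy)-3,6-dimethyl-2-oxo-7-[1-(triethylsilyloxy)butyl]-4,5,6,7,8,8a-hexahydro-2H-cyclohepta[b]furan-8-yl 2-methylpropanoate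
Product: 24 (3R,3aS,6S,7R,8S,8aR)-7-hydroxy-7-(1-hydroxybutyl)-3,6-dimethyl-2-oxooctahydro-2H-cyclohepta[b]furan-8-yl 2-methylpropanoate, via triethylsilyl ether 23 (not isolated)
Conditions: H2 (10 bar), Pd(OH)2/C, EtOAc, rt; filter; then PPTS (cat.), MeOH, 40 °C
Reagents that add atoms: none
Why: Heterogeneous hydrogenation adds both hydrogens to the tetrasubstituted butenolide alkene from the face of H6, away from the arc of the seven-membered ring, so C7 and C11 are set in one event (cis-fused lactone, C11 methyl on the concave side); the tertiary benzyl ether is hydrogenolysed in the same operation and the silyl ether is then removed by acidic methanolysis.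

Step 14
Reactants: 24 (3R,3aS,6S,7R,8S,8aR)-7-hydroxy-7-(1-hydroxybutyl)-3,6-dimethyl-2-oxooctahydro-2H-cyclohepta[b]furan-8-yl 2-methylpropanoate
Product: 26 (3R,3aS,6S,7S,8S,8aR)-7-[(2E)-but-2-enoyl]-7-hydroxy-3,6-dimethyl-2-oxooctahydro-2H-cyclohepta[b]furan-8-yl 2-methylpropanoate, via butanoyl ketone 25 (not isolated)
Conditions: IBX (excess), DMSO, rt; then 80 °C
Reagents that add atoms: none
Why: IBX oxidises the secondary alcohol of the vicinal diol to the ketone without glycol cleavage and, on heating, dehydrogenates the only enolisable α,β-position of that ketone (IBX-mediated ketone dehydrogenation) to the (E)-enone, leaving the ester and lactone α-positions alone.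

**Compound list**

1 | cyclohex-2-en-1-one | O=C1C=CCCC1 | starting material
2 | methylzinc (S)-3-methylcyclohex-1-en-1-olate | C[Zn]OC1=C[C@@H](C)CCC1 | intermediate
3 | (S)-trimethyl[(3-methylcyclohex-1-en-1-yl)oxy]silane | C[Si](C)(C)OC1=C[C@@H](C)CCC1 | intermediate
4 | (2R,3S)-3-methyl-2-(trimethylsilyloxy)cyclohexan-1-one | O=C1[C@H](O[Si](C)(C)C)[C@@H](C)CCC1 | intermediate
5 | (2R,3S)-2-hydroxy-3-methylcyclohexan-1-one | O=C1[C@H](O)[C@@H](C)CCC1 | intermediate
6 | (2R,3S)-2-(benzyloxy)-3-methylcyclohexan-1-one | O=C1[C@H](OCc2ccccc2)[C@@H](C)CCC1 | intermediate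
7 | lithium (5S,6R)-6-(benzyloxy)-5-methylcyclohex-1-en-1-olate | [Li]OC1=CCC[C@H](C)[C@H]1OCc2ccccc2 | intermediate
8 | [(5S,6R)-6-(benzyloxy)-5-methylcyclohex-1-en-1-yl]oxy(trimethyl)silane | C[Si](C)(C)OC1=CCC[C@H](C)[C@H]1OCc2ccccc2 | intermediate
9 | (2R,3S)-2-(benzyloxy)-3-methyl-1-(trimethylsilyloxy)bicyclo[4.1.0]heptane (ring-fusion centres not defined) | C[Si](C)(C)OC12CC1CC[C@H](C)[C@H]2OCc3ccccc3 | intermediate
10 | (2R,3S)-2-(benzyloxy)-6-chloro-3-methylcycloheptan-1-one (C–Cl centre not defined) | O=C1CC(Cl)CC[C@H](C)[C@H]1OCc2ccccc2 | intermediate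
11 | (6S,7R)-7-(benzyloxy)-6-methylcyclohept-2-en-1-one | O=C1C=CCC[C@H](C)[C@H]1OCc2ccccc2 | intermediate
12 | butanal | CCCC=O | starting material
13 | lithium (3S)-2-(benzyloxy)-3-methylcyclohepta-1,6-dien-1-olate | [Li]OC1=C(OCc2ccccc2)[C@@H](C)CCC=C1 | intermediate
14 | lithium 1-[(1R,2S)-1-(benzyloxy)-2-methyl-7-oxocyclohept-5-en-1-yl]butan-1-olate | CCCC(O[Li])[C@]1(OCc2ccccc2)[C@@H](C)CCC=CC1=O | intermediate
15 | (6S,7R)-7-(benzyloxy)-6-methyl-7-[1-(triethylsilyloxy)butyl]cyclohept-2-en-1-one | CCCC(O[Si](CC)(CC)CC)[C@]1(OCc2ccccc2)[C@@H](C)CCC=CC1=O | intermediate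
16 | (1S,6S,7S)-7-(benzyloxy)-6-methyl-7-[1-(triethylsilyloxy)butyl]cyclohept-2-en-1-ol | CCCC(O[Si](CC)(CC)CC)[C@]1(OCc2ccccc2)[C@@H](C)CCC=C[C@@H]1O | intermediate
17 | (1S,6S,7S)-7-(benzyloxy)-6-methyl-7-[1-(triethylsilyloxy)butyl]cyclohept-2-en-1-yl 2-methylpropanoate | CCCC(O[Si](CC)(CC)CC)[C@]1(OCc2ccccc2)[C@@H](C)CCC=C[C@@H]1OC(=O)C(C)C | intermediate
18 | (1S,2R,3R,6S,7S)-7-(benzyloxy)-2,3-dihydroxy-6-methyl-7-[1-(triethylsilyloxy)butyl]cycloheptyl 2-methylpropanoate | CCCC(O[Si](CC)(CC)CC)[C@]1(OCc2ccccc2)[C@@H](C)CC[C@@H](O)[C@@H](O)[C@@H]1OC(=O)C(C)C | intermediate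
19 | (1S,2S,6S,7S)-7-(benzyloxy)-2-hydroxy-6-methyl-3-oxo-7-[1-(triethylsilyloxy)butyl]cycloheptyl 2-methylpropanoate | CCCC(O[Si](CC)(CC)CC)[C@]1(OCc2ccccc2)[C@@H](C)CCC(=O)[C@@H](O)[C@@H]1OC(=O)C(C)C | intermediate
20 | 2-(diethoxyphosphoryl)propanoic acid | CCOP(=O)(OCC)C(C)C(=O)O | starting material
21 | (1S,2S,6S,7S)-7-(benzyloxy)-2-{[2-(diethoxyphosphoryl)propanoyl]oxy}-6-methyl-3-oxo-7-[1-(triethylsilyloxy)butyl]cycloheptyl 2-methylpropanoate | CCCC(O[Si](CC)(CC)CC)[C@]1(OCc2ccccc2)[C@@H](C)CCC(=O)[C@@H](OC(=O)C(C)P(=O)(OCC)OCC)[C@@H]1OC(=O)C(C)C | intermediate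
22 | (6S,7S,8S,8aR)-7-(benzyloxy)-3,6-dimethyl-2-oxo-7-[1-(triethylsilyloxy)butyl]-4,5,6,7,8,8a-hexahydro-2H-cyclohepta[b]furan-8-yl 2-methylpropanoate | CCCC(O[Si](CC)(CC)CC)[C@]1(OCc2ccccc2)[C@@H](C)CCC3=C(C)C(=O)O[C@H]3[C@@H]1OC(=O)C(C)C | intermediate
23 | (3R,3aS,6S,7S,8S,8aR)-7-hydroxy-3,6-dimethyl-2-oxo-7-[1-(triethylsilyloxy)butyl]octahydro-2H-cyclohepta[b]furan-8-yl 2-methylpropanoate | CCCC(O[Si](CC)(CC)CC)[C@]1(O)[C@@H](C)CC[C@@H]2[C@@H](OC(=O)[C@@H]2C)[C@@H]1OC(=O)C(C)C | intermediate
24 | (3R,3aS,6S,7R,8S,8aR)-7-hydroxy-7-(1-hydroxybutyl)-3,6-dimethyl-2-oxooctahydro-2H-cyclohepta[b]furan-8-yl 2-methylpropanoate | CCCC(O)[C@]1(O)[C@@H](C)CC[C@@H]2[C@@H](OC(=O)[C@@H]2C)[C@@H]1OC(=O)C(C)C | intermediate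
25 | (3R,3aS,6S,7S,8S,8aR)-7-butanoyl-7-hydroxy-3,6-dimethyl-2-oxooctahydro-2H-cyclohepta[b]furan-8-yl 2-methylpropanoate | CCCC(=O)[C@]1(O)[C@@H](C)CC[C@@H]2[C@@H](OC(=O)[C@@H]2C)[C@@H]1OC(=O)C(C)C | intermediate
26 | (3R,3aS,6S,7S,8S,8aR)-7-[(2E)-but-2-enoyl]-7-hydroxy-3,6-dimethyl-2-oxooctahydro-2H-cyclohepta[b]furan-8-yl 2-methylpropanoate | C/C=C/C(=O)[C@]1(O)[C@@H](C)CC[C@@H]2[C@@H](OC(=O)[C@@H]2C)[C@@H]1OC(=O)C(C)C | target

**Step count and risks**

Total step count: 14. Longest linear sequence: 14 steps (from 1).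

Steps most likely to fail:

Step 7. The α′-proton is tertiary and lies between two substituted carbons, so deprotonation may be slow and be overtaken by γ-deprotonation. The congested aldolate may also revert before it is silylated, and facial control in the flexible dienolate may be incomplete. The fallback sets the quaternary centre on the six-membered ring before the ring expansion, and it sets out from 6. Equilibrating silylation (TMSOTf, Et3N, CH2Cl2) should give the alkoxy-substituted thermodynamic enol silane F1. A Mukaiyama aldol addition to 12 (BF3·OEt2, CH2Cl2, −78 °C), again anti to the methyl group, gives the β-hydroxy ketone F2. TESOTf with 2,6-lutidine gives its triethylsilyl ether F3, whose ketone has only one enolisable position. LDA/TMSCl then gives the enol silane F4, Et2Zn/CH2I2 gives the siloxycyclopropane F5, and FeCl3/DMF followed by NaOAc/MeOH gives the cycloheptenone 15, where the fallback comes back to the route.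

Step 11. The oxidation may not tell the two secondary hydroxyls apart well enough, may run on to the diketone or cleave the glycol, and the basic medium may cause loss of isobutyrate from the β-acyloxy ketone. The fallback moves the steric differentiation into a protection step, and it sets out from 18. TMSCl (1 equiv) with Et3N in CH2Cl2 at −78 °C should silylate the less hindered C7 hydroxyl to give the mono(trimethylsilyl) ether F6. DCC/DMAP coupling with 20 acylates the C6 hydroxyl to give the phosphonate ester F7. Citric acid in MeOH removes the trimethylsilyl group while the triethylsilyl ether stays, giving the hydroxy phosphonate F8. Dess–Martin periodinane then oxidises C7 to give 21, where the fallback comes back to the route; 21 is cyclised to 22 as in step 12.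

Step 14. The dehydrogenation may stop at the saturated ketone, or the tertiary α-ketol may not survive hot IBX/DMSO (retro-aldol-type cleavage or α-ketol shift). The fallback is a stepwise Saegusa–Ito sequence, and it sets out from 24. IBX in DMSO at room temperature stops at the ketone 25, which is now isolated. TMSOTf/Et3N (CH2Cl2, 0 °C) gives the bis(trimethylsilyl) enol silane F9; enolisation is possible only towards C3. Pd(OAc)2 in MeCN gives the (E)-enone as its C1 trimethylsilyl ether F10, and 1 M HCl in THF removes the silyl group to give 26, where the fallback comes back to the route.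

**Further compounds**

F1 | step 7 | (S)-[2-(benzyloxy)-3-methylcyclohex-1-en-1-yl]oxy(trimethyl)silane | C[Si](C)(C)OC1=C(OCc2ccccc2)[C@@H](C)CCC1
F2 | step 7 | (2R,3S)-2-(benzyloxy)-2-(1-hydroxybutyl)-3-methylcyclohexan-1-one | CCCC(O)[C@]1(OCc2ccccc2)[C@@H](C)CCCC1=O
F3 | step 7 | (2R,3S)-2-(benzyloxy)-3-methyl-2-[1-(triethylsilyloxy)butyl]cyclohexan-1-one | CCCC(O[Si](CC)(CC)CC)[C@]1(OCc2ccccc2)[C@@H](C)CCCC1=O
F4 | step 7 | [(5S,6R)-6-(benzyloxy)-5-methyl-6-[1-(triethylsilyloxy)butyl]cyclohex-1-en-1-yl]oxy(trimethyl)silane | CCCC(O[Si](CC)(CC)CC)[C@]1(OCc2ccccc2)[C@@H](C)CCC=C1O[Si](C)(C)C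
F5 | step 7 | (2R,3S)-2-(benzyloxy)-3-methyl-2-[1-(triethylsilyloxy)butyl]-1-(trimethylsilyloxy)bicyclo[4.1.0]heptane | CCCC(O[Si](CC)(CC)CC)[C@]1(OCc2ccccc2)[C@@H](C)CCC2CC12O[Si](C)(C)C
F6 | step 11 | C7-O-trimethylsilyl ether of diol 18 | CCCC(O[Si](CC)(CC)CC)[C@]1(OCc2ccccc2)[C@@H](C)CC[C@@H](O[Si](C)(C)C)[C@@H](O)[C@@H]1OC(=O)C(C)C
F7 | step 11 | C6-O-[2-(diethoxyphosphoryl)propanoyl] ester of F6 | CCCC(O[Si](CC)(CC)CC)[C@]1(OCc2ccccc2)[C@@H](C)CC[C@@H](O[Si](C)(C)C)[C@@H](OC(=O)C(C)P(=O)(OCC)OCC)[C@@H]1OC(=O)C(C)C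
F8 | step 11 | C7 alcohol formed from F7 by removal of the trimethylsilyl group | CCCC(O[Si](CC)(CC)CC)[C@]1(OCc2ccccc2)[C@@H](C)CC[C@@H](O)[C@@H](OC(=O)C(C)P(=O)(OCC)OCC)[C@@H]1OC(=O)C(C)C
F9 | step 14 | bis(trimethylsilyl) derivative of 25 (C1 silyl ether and C2 enol silane) | CCC=C(O[Si](C)(C)C)[C@]1(O[Si](C)(C)C)[C@@H](C)CC[C@@H]2[C@@H](OC(=O)[C@@H]2C)[C@@H]1OC(=O)C(C)C
F10 | step 14 | C1-O-trimethylsilyl ether of 26 | C/C=C/C(=O)[C@]1(O[Si](C)(C)C)[C@@H](C)CC[C@@H]2[C@@H](OC(=O)[C@@H]2C)[C@@H]1OC(=O)C(C)C
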